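The theta run gains target less steeply late than early: its exponent of time is 0.907 from 4.00 min to 8.00 min, but 0.535 from 8.00 min to 15.0 min. This exponent, the powers of ten of target gained per power of ten of time, is the time exponent s. Both values are readings, and each reading scatters by 1.5 percentage points.

| flask | substrate | reagent in the second phase | remark | time | volume of the second phase over the first |
|---|---|---|---|---|---|
| beta | 0.27 M | 2 equiv | the very flask that is asked about, followed so far |  |  |
| theta | 0.18 M | 2 equiv | run made earlier |  |  |
| flask | 0.27 M | 2.00 equiv |  | 20 min | 1.0 |

| beta: time / min | beta: target / % | theta: time / min | theta: target / % |
|---|---|---|---|
| 0.833 | 5 | 1.00 | 4 |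
| 1.50 | 9 | 2.00 | 11 |
| 3.00 | 19 | 4.00 | 16 |
| 5.00 | 24 | 8.00 | 30 |
| 10.0 | 45 | 15.0 | 42 |

(each reading ± 1.5 percentage points)

- in the second phase: reagent in the second phase; everything else is in the first
- charges count per volume of the first phase; a concentration in a rate is the amount of a species over the volume of its own phase; every rate counts per litre of the first phase
- the analysis behind the earlier runs scatters by 1.5 percentage points, standard deviation
- the earlier runs hold the two phases in the same ratio of volumes as the flask asked about

1. target at 20 min, in percent of the substrate charged
2. the change that raises the amount of target at 20 min, in percent of the substrate charged most ("none" if none brings more than 2 percentage points) (blue / amber / none)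
3. amount of target at 20 min, in percent of the substrate charged, after blue

- blue: doubling the amount of reagent in the second phase, all else as stated
- amber: doubling the transfer coefficient of the reagent in the second phase, all else as stated

Beta is the flask asked about, with substrate as the limiting reagent. Two views of it compete.

The forecaster says: “Overall second order fits: first order in substrate and first order in reagent”. Both runs give that view 0.12 per molar and minute. The forecast is 65%, with blue as the best change, and 88% after it.

I hold that s keeps falling, and I contest the forecast's target at 20 min. Substrate charged times time is the same at the last reading of each run, and the targets read there are 45% and 42%. So beta at 10.0 min stands about where theta ended. With s held at 0.535, beta's last reading rises to 65.2% at 20 min. That is my reckoning, and it lands close to the forecast's 65%, which came from a different one. But s has just fallen by 0.372. One more such fall gives 0.164, so I commit to 50.4%.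

The simulation gives 48.3%. Its best change is blue, worth 9.9 points against 0.15 points for amber, and it reaches 58.2%.

    reagent in the reaction phase ⇌ reagent in the second phase, rate k1*([reagent in the reaction phase] - [reagent in the second phase]/K1) per volume of the first phase (partition coefficient = 2.90, kL = 0.0310 /s)
    substrate + reagent in the reaction phase → target (k = 0.0110 /M/s)
    target → over-reaction product (k = 5.80 × 10⁻⁴ /s)

From 10.0 min to 20 min this flask's s is 0.188, and over-reaction product stands at 25.2% at the end. The forecaster's view has its ground early in this flask: at 2.00 min target is nearly all of the reacted substrate, 12.3% against 0.383% of over-reaction product. Now read the same flask at 8.0 min. Carrying 0.535 back from the 42.4% of target at 10.0 min gives 37.6%. That neighbour flask holds 38.2% of target.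

The runs were computed for substances that don't exist; scatter was added.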